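Assumption: the SMILES is read literally – lactone (3S,4S); the arm on the C4-benzyl ring is (7S,8S) and the arm on the C3-benzyl ring is (7S,8R), where C7 = ArCH(OH) and C8 = CH(CH2OH) in each arm.

Shorthand: Ar′ = 4-(benzyloxy)-3-methoxyphenyl; TBS = tert-butyldimethylsilyl; "A-benzyl" = 4-(benzyloxy)-3-methoxy-5-[(1S,2S)-1-Ar′-1,3-bis(TBS-oxy)propan-2-yl]benzyl; "B-benzyl" = its (1S,2R) diastereomer.

## Retrosynthetic overview

1. Target ⇒ its tetra-O-benzyl tetra-O-TBS derivative (fluoride, then hydrogenolysis). The four benzene rings are bought; the γ-lactone is the only ring made and is closed near the end.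
2. Lactone C3–C4 bond ⇒ direct oxidative cross-coupling of two enolates, an (R)-oxazolidinone imide (arm A) and a methyl ester (arm B). One α-carbon reacts as an oxidatively generated electrophile; the auxiliary fixes C4 and C3 follows by equilibration to the trans lactone.
3. Both halves ⇒ one common arylacetyl (S)-oxazolidinone imide plus O-benzylvanillin: Mg-catalysed anti-aldol gives the (7S,8S) arm, boron syn-aldol gives the (7S,8R) arm.
4. Common imide ⇒ methyl dihydroferulate by ortho-bromination, O-benzylation, Pd-catalysed Reformatsky arylation and N-acylation.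

## Route

Step 1
Reactants: 1 methyl 3-(4-hydroxy-3-methoxyphenyl)propanoate
Product: 2 methyl 3-(3-bromo-4-hydroxy-5-methoxyphenyl)propanoate
Conditions: NBS (1.0 equiv), i-Pr2NH (10 mol%), CH2Cl2, 0 °C
Reagents that add atoms: N-bromosuccinimide, O=C1CCC(=O)N1Br
Why: Electrophilic aromatic bromination under the amine-mediated NBS protocol is ortho-selective for free phenols, and with the para position occupied by the propanoate chain the only position ortho to OH is C5.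

Step 2
Reactants: 2 methyl 3-(3-bromo-4-hydroxy-5-methoxyphenyl)propanoate
Product: 3 methyl 3-[4-(benzyloxy)-3-bromo-5-methoxyphenyl]propanoate
Conditions: BnBr, K2CO3, DMF, rt
Reagents that add atoms: benzyl bromide, BrCc1ccccc1
Why: Williamson ether synthesis on the phenoxide gives a benzyl ether that survives every later base, hydride and acid step and is removed only in the last step.

Step 3
Reactants: 3 methyl 3-[4-(benzyloxy)-3-bromo-5-methoxyphenyl]propanoate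
Product: 4 methyl 3-[4-(benzyloxy)-3-(2-tert-butoxy-2-oxoethyl)-5-methoxyphenyl]propanoate
Conditions: BrZnCH2CO2t-Bu (1.3 equiv), Pd(dba)2 (3 mol%), P(t-Bu)3 (3 mol%), THF, rt
Reagents that add atoms: (2-tert-butoxy-2-oxoethyl)zinc bromide, CC(C)(C)OC(=O)C[Zn]Br
Why: Pd-catalysed α-arylation of a zinc ester enolate (Reformatsky/Negishi-type coupling) runs under neutral conditions that leave the methyl ester untouched and stops at monoarylation.

Step 4
Reactants: 4 methyl 3-[4-(benzyloxy)-3-(2-tert-butoxy-2-oxoethyl)-5-methoxyphenyl]propanoate; 5 (S)-4-benzyloxazolidin-2-one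
Product: 8 (S)-4-benzyl-3-{2-[2-(benzyloxy)-3-methoxy-5-(3-methoxy-3-oxopropyl)phenyl]acetyl}oxazolidin-2-one, via arylacetic acid 6 (not isolated), via mixed pivalic anhydride 7 (not isolated)
Conditions: TFA/CH2Cl2 (1:4), 0 °C → rt; evaporate (PhMe azeotrope); PivCl, Et3N, THF, −20 °C; then LiCl, 5, −20 °C → rt
Reagents that add atoms: none
Why: Acidolysis cleaves only the tert-butyl ester, and the crude acid is N-acylated through its mixed pivalic anhydride (LiCl/Et3N oxazolidinone acylation), installing the auxiliary that controls both side-chain stereocentres.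

Step 5
Reactants: 8 (S)-4-benzyl-3-{2-[2-(benzyloxy)-3-methoxy-5-(3-methoxy-3-oxopropyl)phenyl]acetyl}oxazolidin-2-one; 9 4-(benzyloxy)-3-methoxybenzaldehyde
Product: 11 (S)-4-benzyl-3-{(2S,3S)-2-[2-(benzyloxy)-3-methoxy-5-(3-methoxy-3-oxopropyl)phenyl]-3-Ar′-3-hydroxypropanoyl}oxazolidin-2-one, via dibutylboron enolate 10 (not isolated)
Conditions: Bu2BOTf (1.2 equiv), i-Pr2NEt, CH2Cl2, −78 → 0 °C; 9, −78 → 0 °C; pH 7 buffer, MeOH, H2O2, 0 °C
Reagents that add atoms: none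
Why: Evans boron syn-aldol reaction, in which the Z-dibutylboron enolate of the (S)-benzyl imide reacts through a closed Zimmerman–Traxler chair on the face set by the auxiliary to give the (2S,3S) syn adduct (the 7S,8R arm), while Bu2BOTf/amine does not enolise the methyl ester.

Step 6
Reactants: 11 the (2S,3S) syn-aldol imide
Product: 12 methyl 3-{4-(benzyloxy)-3-[(1S,2R)-1-Ar′-1,3-dihydroxypropan-2-yl]-5-methoxyphenyl}propanoate
Conditions: NaBH4 (4 equiv), THF/H2O (4:1), 0 °C → rt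
Reagents that add atoms: none
Why: Borohydride reduction of the activated N-acyl oxazolidinone in aqueous THF is chemoselective over the methyl ester, releases the auxiliary and touches no stereocentre (the C8 descriptor changes from S to R only because the CIP priorities change).

Step 7
Reactants: 12 the (1S,2R)-diol
Product: 13 methyl 3-{4-(benzyloxy)-3-[(1S,2R)-1-Ar′-1,3-bis(TBS-oxy)propan-2-yl]-5-methoxyphenyl}propanoate
Conditions: TBSOTf (2.5 equiv), 2,6-lutidine, CH2Cl2, −78 → 0 °C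
Reagents that add atoms: tert-butyldimethylsilyl triflate, CC(C)(C)[Si](C)(C)OS(=O)(=O)C(F)(F)F
Why: Silyl triflate silylation protects both hydroxyls in one operation as ethers that tolerate LiN(i-Pr)2, the oxidant and LiBH4.

Step 8
Reactants: 8 the common (S)-arylacetyl imide; 9 4-(benzyloxy)-3-methoxybenzaldehyde
Product: 15 (S)-4-benzyl-3-{(2R,3S)-2-[2-(benzyloxy)-3-methoxy-5-(3-methoxy-3-oxopropyl)phenyl]-3-Ar′-3-hydroxypropanoyl}oxazolidin-2-one, via silylated anti-aldol 14 (not isolated)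
Conditions: MgCl2 (20 mol%), Et3N (2 equiv), Me3SiCl (1.5 equiv), 9 (1.2 equiv), EtOAc, 23 °C; then 1 N HCl/THF (1:5), 0 °C
Reagents that add atoms: none
Why: Evans MgCl2-catalysed direct anti-aldol reaction, in which soft enolisation gives the Mg-chelated Z-enolate, the aldehyde adds through a boat transition state on the face opposite the auxiliary benzyl and Me3SiCl traps the aldolate, giving the (2R,3S) anti adduct (the 7S,8S arm).

Step 9
Reactants: 15 the (2R,3S) anti-aldol imide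
Product: 16 methyl 3-{4-(benzyloxy)-3-[(1S,2S)-1-Ar′-1,3-dihydroxypropan-2-yl]-5-methoxyphenyl}propanoate
Conditions: NaBH4 (4 equiv), THF/H2O (4:1), 0 °C → rt
Reagents that add atoms: none
Why: Chemoselective borohydride reduction of the N-acyl oxazolidinone as in step 6, with no stereocentre touched (C8 becomes S by CIP priority change only).

Step 10
Reactants: 16 the (1S,2S)-diol
Product: 17 methyl 3-{4-(benzyloxy)-3-[(1S,2S)-1-Ar′-1,3-bis(TBS-oxy)propan-2-yl]-5-methoxyphenyl}propanoate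
Conditions: TBSOTf (2.5 equiv), 2,6-lutidine, CH2Cl2, −78 → 0 °C
Reagents that add atoms: tert-butyldimethylsilyl triflate, CC(C)(C)[Si](C)(C)OS(=O)(=O)C(F)(F)F
Why: Silyl triflate silylation of both hydroxyls as in step 7.

Step 11
Reactants: 17 the (1S,2S) bis-silyl methyl ester
Product: 18 3-{4-(benzyloxy)-3-[(1S,2S)-1-Ar′-1,3-bis(TBS-oxy)propan-2-yl]-5-methoxyphenyl}propanoic acid
Conditions: LiOH·H2O (3 equiv), THF/MeOH/H2O (3:1:1), rt; then 1 N HCl to pH 4, 0 °C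
Reagents that add atoms: lithium hydroxide, [Li+].[OH-]
Why: Saponification of the methyl ester is clean because alkyl TBS ethers and aryl benzyl ethers are stable to LiOH and no stereocentre is adjacent to the carboxyl group.

Step 12
Reactants: 18 the (1S,2S) propanoic acid; 19 (R)-4-benzyloxazolidin-2-one
Product: 21 (R)-4-benzyl-3-(3-{4-(benzyloxy)-3-[(1S,2S)-1-Ar′-1,3-bis(TBS-oxy)propan-2-yl]-5-methoxyphenyl}propanoyl)oxazolidin-2-one, via mixed pivalic anhydride 20 (not isolated)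
Conditions: PivCl, Et3N, THF, −20 °C; then LiCl, 19, −20 °C → rt
Reagents that add atoms: none
Why: Mixed-anhydride N-acylation attaches the (R)-auxiliary that will direct the configuration of the future lactone C4.

Step 13
Reactants: 21 the arm-A (R)-imide; 13 the arm-B methyl ester
Product: 24 methyl (2S,3S)-4-[(R)-4-benzyl-2-oxooxazolidin-3-yl]-2-(B-benzyl)-3-(A-benzyl)-4-oxobutanoate, via lithium imide enolate 22 (not isolated), via lithium ester enolate 23 (not isolated)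
Conditions: 21 (1.0 equiv), 13 (1.2 equiv), LiN(i-Pr)2 (2.3 equiv), THF, −78 °C; then Fe(acac)3 (2.3 equiv) in THF, −78 °C → rt
Reagents that add atoms: none
Why: Oxidative enolate heterocoupling, in which Fe(acac)3 (trivalent iron) takes one electron from a lithium enolate to give an electrophilic α-carbonyl radical (an enolonium-type α-carbon of inverted polarity) that is captured by the second enolate, so two normally nucleophilic α-carbons are joined; the bond forms on the face of the chelated Z-imide enolate opposite the auxiliary benzyl, setting the future C4 as S, while the ester α-carbon forms as an epimer mixture that step 14 converges (the different aggregation and oxidation potentials of imide and ester enolates favour cross-coupling).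

Step 14
Reactants: 24 the coupled succinate (with its C2 epimer)
Product: 26 (3S,4S)-3-(B-benzyl)-4-(A-benzyl)dihydrofuran-2(3H)-one (tetra-O-benzyl tetra-O-TBS derivative of the target), via hydroxy ester 25 (not isolated)
Conditions: LiBH4 (1.5 equiv), H2O (1.5 equiv), Et2O/THF, 0 °C; aq. NH4Cl; then DBU (0.5 equiv), PhMe, rt
Reagents that add atoms: none
Why: LiBH4 reduces the imide carbonyl chemoselectively to the primary alcohol, which lactonises onto the methyl ester, and DBU epimerisation α to the lactone carbonyl delivers the thermodynamically favoured trans-3,4-dibenzyl lactone, setting C3 as S relative to the fixed C4.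

Step 15
Reactants: 26 the fully protected lactone
Product: 27 tetra-O-benzyl derivative of the target (all four phenols benzylated and all four alcohols free)
Conditions: Bu4NF (8 equiv), AcOH (8 equiv), THF, 0 °C → rt
Reagents that add atoms: none
Why: Fluoride desilylation buffered with AcOH removes all four TBS ethers without opening the lactone or ionising the benzylic carbinols.

Step 16
Reactants: 27 the tetra-O-benzyl lactone
Product: 28 target CNP0113972.1
Conditions: H2 (1 atm), 10% Pd/C, EtOAc/THF (1:1), rt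
Reagents that add atoms: none
Why: Catalytic hydrogenolysis cleaves the four aryl benzyl ethers much faster than the secondary benzylic C–OH bonds under neutral aprotic conditions and leaves no reagent residues with the polyphenolic product.

## Compound list

1 | methyl 3-(4-hydroxy-3-methoxyphenyl)propanoate (methyl dihydroferulate) | COC(=O)CCc1ccc(O)c(OC)c1 | starting material
2 | methyl 3-(3-bromo-4-hydroxy-5-methoxyphenyl)propanoate | COC(=O)CCc1cc(OC)c(O)c(Br)c1 | intermediate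
3 | methyl 3-[4-(benzyloxy)-3-bromo-5-methoxyphenyl]propanoate | COC(=O)CCc1cc(OC)c(OCc2ccccc2)c(Br)c1 | intermediate
4 | methyl 3-[4-(benzyloxy)-3-(2-tert-butoxy-2-oxoethyl)-5-methoxyphenyl]propanoate | COC(=O)CCc1cc(OC)c(OCc2ccccc2)c(CC(=O)OC(C)(C)C)c1 | intermediate
5 | (S)-4-benzyloxazolidin-2-one | O=C1OC[C@H](Cc2ccccc2)N1 | starting material
6 | 2-[2-(benzyloxy)-3-methoxy-5-(3-methoxy-3-oxopropyl)phenyl]acetic acid (formed in situ) | COC(=O)CCc1cc(OC)c(OCc2ccccc2)c(CC(=O)O)c1 | intermediate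
7 | mixed pivalic anhydride of 6 (formed in situ) | COC(=O)CCc1cc(OC)c(OCc2ccccc2)c(CC(=O)OC(=O)C(C)(C)C)c1 | intermediate
8 | (S)-4-benzyl-3-{2-[2-(benzyloxy)-3-methoxy-5-(3-methoxy-3-oxopropyl)phenyl]acetyl}oxazolidin-2-one | COC(=O)CCc1cc(OC)c(OCc2ccccc2)c(CC(=O)N2C(=O)OC[C@@H]2Cc2ccccc2)c1 | intermediate
9 | 4-(benzyloxy)-3-methoxybenzaldehyde (O-benzylvanillin) | COc1cc(C=O)ccc1OCc1ccccc1 | starting material
10 | (Z)-dibutylboron enolate of 8 (formed in situ) | COC(=O)CCc1cc(OC)c(OCc2ccccc2)c(/C=C(\OB(CCCC)CCCC)N2C(=O)OC[C@@H]2Cc2ccccc2)c1 | intermediate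
11 | (S)-4-benzyl-3-{(2S,3S)-2-[2-(benzyloxy)-3-methoxy-5-(3-methoxy-3-oxopropyl)phenyl]-3-[4-(benzyloxy)-3-methoxyphenyl]-3-hydroxypropanoyl}oxazolidin-2-one | COC(=O)CCc1cc(OC)c(OCc2ccccc2)c([C@H](C(=O)N2C(=O)OC[C@@H]2Cc2ccccc2)[C@H](O)c2ccc(OCc3ccccc3)c(OC)c2)c1 | intermediate
12 | methyl 3-{4-(benzyloxy)-3-[(1S,2R)-1-[4-(benzyloxy)-3-methoxyphenyl]-1,3-dihydroxypropan-2-yl]-5-methoxyphenyl}propanoate | COC(=O)CCc1cc(OC)c(OCc2ccccc2)c([C@H](CO)[C@H](O)c2ccc(OCc3ccccc3)c(OC)c2)c1 | intermediate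
13 | methyl 3-{4-(benzyloxy)-3-[(1S,2R)-1-[4-(benzyloxy)-3-methoxyphenyl]-1,3-bis(tert-butyldimethylsilyloxy)propan-2-yl]-5-methoxyphenyl}propanoate | COC(=O)CCc1cc(OC)c(OCc2ccccc2)c([C@H](CO[Si](C)(C)C(C)(C)C)[C@H](O[Si](C)(C)C(C)(C)C)c2ccc(OCc3ccccc3)c(OC)c2)c1 | intermediate
14 | O-trimethylsilyl ether of 15 (formed in situ) | COC(=O)CCc1cc(OC)c(OCc2ccccc2)c([C@@H](C(=O)N2C(=O)OC[C@@H]2Cc2ccccc2)[C@H](O[Si](C)(C)C)c2ccc(OCc3ccccc3)c(OC)c2)c1 | intermediate
15 | (S)-4-benzyl-3-{(2R,3S)-2-[2-(benzyloxy)-3-methoxy-5-(3-methoxy-3-oxopropyl)phenyl]-3-[4-(benzyloxy)-3-methoxyphenyl]-3-hydroxypropanoyl}oxazolidin-2-one | COC(=O)CCc1cc(OC)c(OCc2ccccc2)c([C@@H](C(=O)N2C(=O)OC[C@@H]2Cc2ccccc2)[C@H](O)c2ccc(OCc3ccccc3)c(OC)c2)c1 | intermediate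
16 | methyl 3-{4-(benzyloxy)-3-[(1S,2S)-1-[4-(benzyloxy)-3-methoxyphenyl]-1,3-dihydroxypropan-2-yl]-5-methoxyphenyl}propanoate | COC(=O)CCc1cc(OC)c(OCc2ccccc2)c([C@@H](CO)[C@H](O)c2ccc(OCc3ccccc3)c(OC)c2)c1 | intermediate
17 | methyl 3-{4-(benzyloxy)-3-[(1S,2S)-1-[4-(benzyloxy)-3-methoxyphenyl]-1,3-bis(tert-butyldimethylsilyloxy)propan-2-yl]-5-methoxyphenyl}propanoate | COC(=O)CCc1cc(OC)c(OCc2ccccc2)c([C@@H](CO[Si](C)(C)C(C)(C)C)[C@H](O[Si](C)(C)C(C)(C)C)c2ccc(OCc3ccccc3)c(OC)c2)c1 | intermediate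
18 | 3-{4-(benzyloxy)-3-[(1S,2S)-1-[4-(benzyloxy)-3-methoxyphenyl]-1,3-bis(tert-butyldimethylsilyloxy)propan-2-yl]-5-methoxyphenyl}propanoic acid | OC(=O)CCc1cc(OC)c(OCc2ccccc2)c([C@@H](CO[Si](C)(C)C(C)(C)C)[C@H](O[Si](C)(C)C(C)(C)C)c2ccc(OCc3ccccc3)c(OC)c2)c1 | intermediate
19 | (R)-4-benzyloxazolidin-2-one | O=C1OC[C@@H](Cc2ccccc2)N1 | starting material
20 | mixed pivalic anhydride of 18 (formed in situ) | CC(C)(C)C(=O)OC(=O)CCc1cc(OC)c(OCc2ccccc2)c([C@@H](CO[Si](C)(C)C(C)(C)C)[C@H](O[Si](C)(C)C(C)(C)C)c2ccc(OCc3ccccc3)c(OC)c2)c1 | intermediate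
21 | (R)-4-benzyl-3-(3-{4-(benzyloxy)-3-[(1S,2S)-1-[4-(benzyloxy)-3-methoxyphenyl]-1,3-bis(tert-butyldimethylsilyloxy)propan-2-yl]-5-methoxyphenyl}propanoyl)oxazolidin-2-one | O=C(CCc1cc(OC)c(OCc2ccccc2)c([C@@H](CO[Si](C)(C)C(C)(C)C)[C@H](O[Si](C)(C)C(C)(C)C)c2ccc(OCc3ccccc3)c(OC)c2)c1)N1C(=O)OC[C@H]1Cc1ccccc1 | intermediate
22 | lithium (Z)-enolate of imide 21 (formed in situ) | [Li]O/C(=C\Cc1cc(OC)c(OCc2ccccc2)c([C@@H](CO[Si](C)(C)C(C)(C)C)[C@H](O[Si](C)(C)C(C)(C)C)c2ccc(OCc3ccccc3)c(OC)c2)c1)N1C(=O)OC[C@H]1Cc1ccccc1 | intermediate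
23 | lithium enolate of ester 13 (formed in situ) | CO/C(O[Li])=C\Cc1cc(OC)c(OCc2ccccc2)c([C@H](CO[Si](C)(C)C(C)(C)C)[C@H](O[Si](C)(C)C(C)(C)C)c2ccc(OCc3ccccc3)c(OC)c2)c1 | intermediate
24 | methyl (2S,3S)-4-[(R)-4-benzyl-2-oxooxazolidin-3-yl]-2-(B-benzyl)-3-(A-benzyl)-4-oxobutanoate (formed together with its C2 epimer) | COC(=O)[C@@H](Cc1cc(OC)c(OCc2ccccc2)c([C@H](CO[Si](C)(C)C(C)(C)C)[C@H](O[Si](C)(C)C(C)(C)C)c2ccc(OCc3ccccc3)c(OC)c2)c1)[C@H](Cc1cc(OC)c(OCc2ccccc2)c([C@@H](CO[Si](C)(C)C(C)(C)C)[C@H](O[Si](C)(C)C(C)(C)C)c2ccc(OCc3ccccc3)c(OC)c2)c1)C(=O)N1C(=O)OC[C@H]1Cc1ccccc1 | intermediate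
25 | methyl (2S,3S)-2-(B-benzyl)-3-(A-benzyl)-4-hydroxybutanoate (formed in situ) | COC(=O)[C@@H](Cc1cc(OC)c(OCc2ccccc2)c([C@H](CO[Si](C)(C)C(C)(C)C)[C@H](O[Si](C)(C)C(C)(C)C)c2ccc(OCc3ccccc3)c(OC)c2)c1)[C@H](Cc1cc(OC)c(OCc2ccccc2)c([C@@H](CO[Si](C)(C)C(C)(C)C)[C@H](O[Si](C)(C)C(C)(C)C)c2ccc(OCc3ccccc3)c(OC)c2)c1)CO | intermediate
26 | (3S,4S)-3-(B-benzyl)-4-(A-benzyl)dihydrofuran-2(3H)-one (tetra-O-benzyl tetra-O-TBS target) | COc1cc([C@@H](O[Si](C)(C)C(C)(C)C)[C@H](CO[Si](C)(C)C(C)(C)C)c2cc(C[C@@H]3COC(=O)[C@H]3Cc3cc(OC)c(OCc4ccccc4)c([C@H](CO[Si](C)(C)C(C)(C)C)[C@H](O[Si](C)(C)C(C)(C)C)c4ccc(OCc5ccccc5)c(OC)c4)c3)cc(OC)c2OCc2ccccc2)ccc1OCc1ccccc1 | intermediate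
27 | tetra-O-benzyl target (four aryl benzyl ethers, four free alcohols) | COc1cc([C@@H](O)[C@H](CO)c2cc(C[C@@H]3COC(=O)[C@H]3Cc3cc(OC)c(OCc4ccccc4)c([C@H](CO)[C@H](O)c4ccc(OCc5ccccc5)c(OC)c4)c3)cc(OC)c2OCc2ccccc2)ccc1OCc1ccccc1 | intermediate
28 | CNP0113972.1 | COc1cc([C@@H](O)[C@H](CO)c2cc(C[C@@H]3COC(=O)[C@H]3Cc3cc(OC)c(O)c([C@H](CO)[C@H](O)c4ccc(O)c(OC)c4)c3)cc(OC)c2O)ccc1O | target

## Step count and risks

Total: 16 steps. Longest linear sequence: 13 steps (steps 1–4, 8–12, 13–16).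

**Step 13 (oxidative enolate cross-coupling of two large fragments; homocoupling, low conversion or poor facial control are possible).** The fallback sets out from 13 and returns at 24. Instead of generating the electrophilic α-carbon by in-situ oxidation, it is made as a discrete compound. The potassium enolate of 13 (KN(SiMe3)2, THF, −78 °C) is hydroxylated with 2-(phenylsulfonyl)-3-phenyloxaziridine to the α-hydroxy ester F1 (both C2 epimers). Tf2O/2,6-lutidine (CH2Cl2, −78 °C) converts it into the α-triflyloxy ester F2. The sodium enolate of 21 (NaN(SiMe3)2, THF, −78 °C) then displaces the triflate by SN2 on its face opposite the auxiliary benzyl to give 24, again as a pair of C2 epimers that step 14 converges.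

**Step 8 (Mg-catalysed anti-aldol with an arylacetyl imide and an electron-rich aldehyde; reactivity and anti selectivity are not assured).** The fallback sets out from 4 and returns at 17. Compound 4 is taken through the sequence of step 4 with the (R)-auxiliary 19 to give the enantiomeric-auxiliary imide F3. Its dibutylboron enolate F4 (Bu2BOTf, i-Pr2NEt, CH2Cl2) adds to 9 in a boron syn-aldol reaction to give the (2R,3R) syn adduct F5. NaBH4 (THF/H2O) gives the (1R,2S)-diol F6, which has the correct C8 but the wrong C7. TBSCl/imidazole silylates only the primary hydroxyl to give the mono-silyl ether F7. Mitsunobu inversion (4-nitrobenzoic acid, PPh3, DIAD, PhMe, 0 °C) gives the (1S,2S) 4-nitrobenzoate F8. K2CO3/MeOH removes the benzoate to give the (1S,2S) secondary alcohol F9, and TBSOTf/2,6-lutidine silylates it to 17.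

**Step 14 (hydride must reduce a hindered imide next to a methyl ester without over-reducing the lactone that forms).** The fallback sets out from 24 and returns at 25. LiOH/H2O2 (THF/H2O, 0 °C) cleaves the auxiliary hydrolytically to the succinic half-ester acid F10. BH3·SMe2 (THF, 0 °C) reduces the carboxylic acid but not the methyl ester to give hydroxy ester 25, which is lactonised and equilibrated with DBU as in step 14 to 26.

## Further compounds

F1 | step 13 | methyl 2-hydroxy-3-{4-(benzyloxy)-3-[(1S,2R)-1-Ar′-1,3-bis(TBS-oxy)propan-2-yl]-5-methoxyphenyl}propanoate (C2 epimers) | COC(=O)C(O)Cc1cc(OC)c(OCc2ccccc2)c([C@H](CO[Si](C)(C)C(C)(C)C)[C@H](O[Si](C)(C)C(C)(C)C)c2ccc(OCc3ccccc3)c(OC)c2)c1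
F2 | step 13 | methyl 2-(trifluoromethylsulfonyloxy)-3-{4-(benzyloxy)-3-[(1S,2R)-1-Ar′-1,3-bis(TBS-oxy)propan-2-yl]-5-methoxyphenyl}propanoate (C2 epimers) | COC(=O)C(OS(=O)(=O)C(F)(F)F)Cc1cc(OC)c(OCc2ccccc2)c([C@H](CO[Si](C)(C)C(C)(C)C)[C@H](O[Si](C)(C)C(C)(C)C)c2ccc(OCc3ccccc3)c(OC)c2)c1
F3 | step 8 | (R)-4-benzyl-3-{2-[2-(benzyloxy)-3-methoxy-5-(3-methoxy-3-oxopropyl)phenyl]acetyl}oxazolidin-2-one | COC(=O)CCc1cc(OC)c(OCc2ccccc2)c(CC(=O)N2C(=O)OC[C@H]2Cc2ccccc2)c1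
F4 | step 8 | (Z)-dibutylboron enolate of F3 | COC(=O)CCc1cc(OC)c(OCc2ccccc2)c(/C=C(\OB(CCCC)CCCC)N2C(=O)OC[C@H]2Cc2ccccc2)c1
F5 | step 8 | (R)-4-benzyl-3-{(2R,3R)-2-[2-(benzyloxy)-3-methoxy-5-(3-methoxy-3-oxopropyl)phenyl]-3-Ar′-3-hydroxypropanoyl}oxazolidin-2-one | COC(=O)CCc1cc(OC)c(OCc2ccccc2)c([C@@H](C(=O)N2C(=O)OC[C@H]2Cc2ccccc2)[C@@H](O)c2ccc(OCc3ccccc3)c(OC)c2)c1
F6 | step 8 | methyl 3-{4-(benzyloxy)-3-[(1R,2S)-1-Ar′-1,3-dihydroxypropan-2-yl]-5-methoxyphenyl}propanoate | COC(=O)CCc1cc(OC)c(OCc2ccccc2)c([C@@H](CO)[C@@H](O)c2ccc(OCc3ccccc3)c(OC)c2)c1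
F7 | step 8 | methyl 3-{4-(benzyloxy)-3-[(1R,2S)-1-Ar′-1-hydroxy-3-(TBS-oxy)propan-2-yl]-5-methoxyphenyl}propanoate | COC(=O)CCc1cc(OC)c(OCc2ccccc2)c([C@@H](CO[Si](C)(C)C(C)(C)C)[C@@H](O)c2ccc(OCc3ccccc3)c(OC)c2)c1
F8 | step 8 | methyl 3-{4-(benzyloxy)-3-[(1S,2S)-1-Ar′-1-(4-nitrobenzoyloxy)-3-(TBS-oxy)propan-2-yl]-5-methoxyphenyl}propanoate | COC(=O)CCc1cc(OC)c(OCc2ccccc2)c([C@@H](CO[Si](C)(C)C(C)(C)C)[C@H](OC(=O)c2ccc(cc2)[N+](=O)[O-])c2ccc(OCc3ccccc3)c(OC)c2)c1
F9 | step 8 | methyl 3-{4-(benzyloxy)-3-[(1S,2S)-1-Ar′-1-hydroxy-3-(TBS-oxy)propan-2-yl]-5-methoxyphenyl}propanoate | COC(=O)CCc1cc(OC)c(OCc2ccccc2)c([C@@H](CO[Si](C)(C)C(C)(C)C)[C@H](O)c2ccc(OCc3ccccc3)c(OC)c2)c1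
F10 | step 14 | (2S,3S)-2-(A-benzyl)-3-(B-benzyl)-4-methoxy-4-oxobutanoic acid | COC(=O)[C@@H](Cc1cc(OC)c(OCc2ccccc2)c([C@H](CO[Si](C)(C)C(C)(C)C)[C@H](O[Si](C)(C)C(C)(C)C)c2ccc(OCc3ccccc3)c(OC)c2)c1)[C@H](Cc1cc(OC)c(OCc2ccccc2)c([C@@H](CO[Si](C)(C)C(C)(C)C)[C@H](O[Si](C)(C)C(C)(C)C)c2ccc(OCc3ccccc3)c(OC)c2)c1)C(=O)O
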